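## Retrosynthetic overview

1. Target 13 ⇐ half-ester 12 (BH3 reduces the acid, not the ester) ⇐ all-trans diester 11 (hydrolysis of the less hindered C3 ester). The two carboxyl termini are told apart only after ring closure.
2. 11 ⇐ seco-diester 9: ring B, the only ring built (both arenes are bought), is closed last by a quinone-methide Friedel–Crafts alkylation (C1–C8a). 9 is C2-symmetric, so its two benzyl groups are homotopic.
3. 9 ⇐ bis-imide 7: key disconnection C2–C3. Two identical enolate α-carbons are joined, one of them reversed in polarity as a trivalent-iodine enolonium species; an oxazolidinone auxiliary on each half sets both stereocentres (2S,3S).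
4. 7 ⇐ imide 4 ⇐ dihydroferulic acid 1 + (R)-4-benzyloxazolidin-2-one 2.
5. The target reads as (1R,2S,3S), all-trans. C2 and C3 come from the coupling, C1 from the 1,2-trans ring closure.

Assumption: target locants (C1 = ArCH, C2 = CHCO2Me, C3 = CHCH2OH, C4 = CH2, ring A = fused arene) are used for the tetralins; 1 and 2 are taken as inexpensive catalogue compounds.

## Route

Step 1
Reactants: 1 3-(4-hydroxy-3-methoxyphenyl)propanoic acid; 2 (R)-4-benzyloxazolidin-2-one
Product: 4 4-{3-[(4R)-4-benzyl-2-oxo-1,3-oxazolidin-3-yl]-3-oxopropyl}-2-methoxyphenyl pivalate, via mixed pivalic anhydride 3 (not isolated)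
Conditions: t-BuCOCl (2.3 equiv), Et3N (4 equiv), THF, −20 → 0 °C; then 2, LiCl, rt
Reagents that add atoms: pivaloyl chloride, CC(C)(C)C(=O)Cl
Why: Excess pivaloyl chloride caps the phenol as its pivalate and turns the acid into the mixed pivalic anhydride, which acylates the oxazolidinone nitrogen at its unhindered carbonyl under LiCl/Et3N activation (mixed-anhydride N-acylation of an Evans auxiliary); no stereocentre is formed.

Step 2
Reactants: 4 4-{3-[(4R)-4-benzyl-2-oxo-1,3-oxazolidin-3-yl]-3-oxopropyl}-2-methoxyphenyl pivalate (two molecules)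
Product: 7 (2S,3S)-1,4-bis[(4R)-4-benzyl-2-oxo-1,3-oxazolidin-3-yl]-2,3-bis{[3-methoxy-4-(pivaloyloxy)phenyl]methyl}butane-1,4-dione, via lithium Z-enolate 5 (not isolated), via iodanyl enolonium species 6 (not isolated)
Conditions: LiN(i-Pr)2 (1.05 equiv), THF, −78 °C; then PhI(OAc)2 (0.5 equiv), −78 → 0 °C
Reagents that add atoms: none
Why: Oxidative enolate homocoupling with trivalent iodine, in which half of the chelated Z-enolate 5 is converted by PhI(OAc)2 into the iodanyl species 6 (an enolonium, i.e. α-carbonyl cation, equivalent) that is attacked at its α-carbon by a second enolate with loss of PhI, so that two normally nucleophilic α-carbons are joined, each new stereocentre forming on the face away from the auxiliary benzyl group to give the C2-symmetric (2S,3S) isomer rather than the meso compound, as is known for oxidative dimerisation of 3-(3-arylpropanoyl)oxazolidinones.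

Step 3
Reactants: 7 (2S,3S)-1,4-bis[(4R)-4-benzyl-2-oxo-1,3-oxazolidin-3-yl]-2,3-bis{[3-methoxy-4-(pivaloyloxy)phenyl]methyl}butane-1,4-dione
Product: 9 dimethyl (2S,3S)-2,3-bis[(4-hydroxy-3-methoxyphenyl)methyl]butanedioate, via bis-pivalate dimethyl ester 8 (not isolated)
Conditions: Yb(OTf)3 (10 mol%), MeOH, 60 °C; then K2CO3 (20 mol%), MeOH, 40 °C
Reagents that add atoms: methanol, CO
Why: Lewis-acid-catalysed methanolysis of the chelated exocyclic imide carbonyl (transesterification under non-basic conditions, so the α-stereocentres are not epimerised) releases the recoverable auxiliary, and mild carbonate-catalysed methanolysis then removes the two aryl pivalates without touching either stereocentre.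

Step 4
Reactants: 9 dimethyl (2S,3S)-2,3-bis[(4-hydroxy-3-methoxyphenyl)methyl]butanedioate
Product: 11 dimethyl (1R,2S,3S)-7-hydroxy-1-(4-hydroxy-3-methoxyphenyl)-6-methoxy-1,2,3,4-tetrahydronaphthalene-2,3-dicarboxylate, via p-quinone methide 10 (not isolated)
Conditions: DDQ (1.0 equiv, slow addition), CH2Cl2/1,4-dioxane, 0 °C; then CF3CO2H, 0 °C → rt
Reagents that add atoms: none
Why: Biomimetic quinone-methide Friedel–Crafts cyclisation, in which DDQ dehydrogenates one of the two homotopic p-hydroxybenzyl groups to p-quinone methide 10 and, on protonation, ring A attacks the benzylic cation para to its OMe group through a chair-like transition state with the aryl group and both ester groups equatorial, which sets C1 trans to C2 (1R) and gives the all-trans tetralin.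

Step 5
Reactants: 11 dimethyl (1R,2S,3S)-7-hydroxy-1-(4-hydroxy-3-methoxyphenyl)-6-methoxy-1,2,3,4-tetrahydronaphthalene-2,3-dicarboxylate
Product: 12 (1R,2S,3S)-7-hydroxy-1-(4-hydroxy-3-methoxyphenyl)-6-methoxy-2-(methoxycarbonyl)-1,2,3,4-tetrahydronaphthalene-3-carboxylic acid
Conditions: LiOH (3.3 equiv), THF/H2O, 0 °C → rt, N2; then 1 M HCl
Reagents that add atoms: lithium hydroxide, [Li+].[OH-]
Why: Regioselective saponification, in which hydroxide attacks the C3 ester (flanked only by the ring CH2) faster than the C2 ester shielded by the C1 aryl group and the carboxylate formed suppresses the second hydrolysis, while the all-trans arrangement is the thermodynamic one so base cannot scramble C2 or C3.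

Step 6
Reactants: 12 (1R,2S,3S)-7-hydroxy-1-(4-hydroxy-3-methoxyphenyl)-6-methoxy-2-(methoxycarbonyl)-1,2,3,4-tetrahydronaphthalene-3-carboxylic acid
Product: 13 methyl (1R,2S,3S)-7-hydroxy-1-(4-hydroxy-3-methoxyphenyl)-3-(hydroxymethyl)-6-methoxy-1,2,3,4-tetrahydronaphthalene-2-carboxylate
Conditions: BH3·THF (4 equiv), THF, 0 °C → rt; MeOH quench
Reagents that add atoms: none
Why: Chemoselective borane reduction of a carboxylic acid beside a methyl ester (via the acyloxyborane) gives the primary alcohol, the trans hydroxy ester cannot lactonise without forming a strained trans-fused lactone, and no stereocentre is affected.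

## Compound list

1 | 3-(4-hydroxy-3-methoxyphenyl)propanoic acid (dihydroferulic acid) | COc1cc(CCC(=O)O)ccc1O | starting material
2 | (R)-4-benzyloxazolidin-2-one | O=C1N[C@H](Cc2ccccc2)CO1 | starting material
3 | 3-[3-methoxy-4-(pivaloyloxy)phenyl]propanoic pivalic anhydride | CC(C)(C)C(=O)OC(=O)CCc1ccc(OC(=O)C(C)(C)C)c(OC)c1 | intermediate
4 | 4-{3-[(4R)-4-benzyl-2-oxo-1,3-oxazolidin-3-yl]-3-oxopropyl}-2-methoxyphenyl pivalate | CC(C)(C)C(=O)Oc1ccc(CCC(=O)N2C(=O)OC[C@H]2Cc2ccccc2)cc1OC | intermediate
5 | lithium (Z)-enolate of 4 | [Li]O/C(=C\Cc1ccc(OC(=O)C(C)(C)C)c(OC)c1)N1C(=O)OC[C@H]1Cc1ccccc1 | intermediate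
6 | 4-{2-[acetoxy(phenyl)iodanyl]-3-[(4R)-4-benzyl-2-oxo-1,3-oxazolidin-3-yl]-3-oxopropyl}-2-methoxyphenyl pivalate (C-bound form of the trivalent-iodine enolate; configuration at the iodine-bearing carbon not defined) | CC(=O)OI(c1ccccc1)C(Cc1ccc(OC(=O)C(C)(C)C)c(OC)c1)C(=O)N1C(=O)OC[C@H]1Cc1ccccc1 | intermediate
7 | (2S,3S)-1,4-bis[(4R)-4-benzyl-2-oxo-1,3-oxazolidin-3-yl]-2,3-bis{[3-methoxy-4-(pivaloyloxy)phenyl]methyl}butane-1,4-dione | O=C(N1C(=O)OC[C@H]1Cc1ccccc1)[C@@H](Cc1ccc(OC(=O)C(C)(C)C)c(OC)c1)[C@H](Cc1ccc(OC(=O)C(C)(C)C)c(OC)c1)C(=O)N1C(=O)OC[C@H]1Cc1ccccc1 | intermediate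
8 | dimethyl (2S,3S)-2,3-bis{[3-methoxy-4-(pivaloyloxy)phenyl]methyl}butanedioate | COC(=O)[C@@H](Cc1ccc(OC(=O)C(C)(C)C)c(OC)c1)[C@H](Cc1ccc(OC(=O)C(C)(C)C)c(OC)c1)C(=O)OC | intermediate
9 | dimethyl (2S,3S)-2,3-bis[(4-hydroxy-3-methoxyphenyl)methyl]butanedioate | COC(=O)[C@@H](Cc1ccc(O)c(OC)c1)[C@H](Cc1ccc(O)c(OC)c1)C(=O)OC | intermediate
10 | dimethyl (2S,3S)-2-[(4-hydroxy-3-methoxyphenyl)methyl]-3-[(3-methoxy-4-oxocyclohexa-2,5-dien-1-ylidene)methyl]butanedioate | COC(=O)[C@@H](C=C1C=CC(=O)C(OC)=C1)[C@H](Cc1ccc(O)c(OC)c1)C(=O)OC | intermediate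
11 | dimethyl (1R,2S,3S)-7-hydroxy-1-(4-hydroxy-3-methoxyphenyl)-6-methoxy-1,2,3,4-tetrahydronaphthalene-2,3-dicarboxylate | COC(=O)[C@@H]1[C@@H](C(=O)OC)Cc2cc(OC)c(O)cc2[C@H]1c1ccc(O)c(OC)c1 | intermediate
12 | (1R,2S,3S)-7-hydroxy-1-(4-hydroxy-3-methoxyphenyl)-6-methoxy-2-(methoxycarbonyl)-1,2,3,4-tetrahydronaphthalene-3-carboxylic acid | COC(=O)[C@@H]1[C@@H](C(=O)O)Cc2cc(OC)c(O)cc2[C@H]1c1ccc(O)c(OC)c1 | intermediate
13 | methyl (1R,2S,3S)-7-hydroxy-1-(4-hydroxy-3-methoxyphenyl)-3-(hydroxymethyl)-6-methoxy-1,2,3,4-tetrahydronaphthalene-2-carboxylate | COC(=O)[C@@H]1[C@@H](CO)Cc2cc(OC)c(O)cc2[C@H]1c1ccc(O)c(OC)c1 | target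

## Step count and risks

Total steps: 6. Longest linear sequence: 6 (1 → 13).

The three steps most likely to fail are steps 4, 3 and 5, in that order.

Step 4 is the weakest. Compound 9 carries two equivalent p-hydroxybenzyl groups and the product 11 is itself an oxidisable p-alkylphenol. Double oxidation, over-oxidation of 11 and tautomerisation of 10 to a benzylidene succinate can all compete, so the yield is capped near the statistical value and unchanged 9 must be recycled. The fallback sets out from 9 and uncouples oxidation from ring closure. DDQ in CH2Cl2/MeOH at 0 °C lets methanol intercept the quinone methide at once. The mono-ether dimethyl (2R,3S)-2-[(4-hydroxy-3-methoxyphenyl)(methoxy)methyl]-3-[(4-hydroxy-3-methoxyphenyl)methyl]butanedioate F2 (arrangement at C2 and C3 as in 9, both epimers at the new carbon) is separated from 9 and from the bis-ether. BF3·OEt2 in CH2Cl2 at −40 °C then ionises the benzylic ether under non-oxidising conditions and closes the ring, which brings the route back at 11.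

Step 3 may stall because each imide carbonyl is flanked by a branched α-carbon. Slow methanolysis, attack at the ring carbamate, or sluggish pivalate cleavage are all possible, and forcing it with alkoxide would risk epimerisation to the meso diester. The fallback sets out from 7 and replaces transesterification by hydrolysis and re-esterification. LiOH/H2O2 in THF/H2O at 0 °C cleaves both exocyclic imide bonds and both aryl pivalates to give (2S,3S)-2,3-bis[(4-hydroxy-3-methoxyphenyl)methyl]butanedioic acid F1. Fischer esterification (MeOH, catalytic H2SO4, reflux) returns to 9.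

Step 5 relies only on the steric difference between the C3 and C2 esters. Some hydrolysis at C2 or double hydrolysis would give inseparable acid mixtures. The fallback sets out from 11 and differentiates the esters by reduction instead of hydrolysis. LiBH4 (THF, 0 °C → rt, excess to cover the two phenols) reduces the accessible C3 ester directly to the hydroxymethyl group and leaves the shielded C2 ester, so the route comes back at 13 and skips 12. This path passes through no new compound (entry F0).

Further compounds
F1 | step 3 | (2S,3S)-2,3-bis[(4-hydroxy-3-methoxyphenyl)methyl]butanedioic acid | OC(=O)[C@@H](Cc1ccc(O)c(OC)c1)[C@H](Cc1ccc(O)c(OC)c1)C(=O)O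
F2 | step 4 | dimethyl (2R,3S)-2-[(4-hydroxy-3-methoxyphenyl)(methoxy)methyl]-3-[(4-hydroxy-3-methoxyphenyl)methyl]butanedioate | COC(=O)[C@@H](C(OC)c1ccc(O)c(OC)c1)[C@H](Cc1ccc(O)c(OC)c1)C(=O)OC
F0 | step 5 | none | none
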